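The spring run ends at 0.0201 M of Xp from a charge of 0.0480 M. The autumn run, at the same time and with the same Xc charged, ends at 0.0740 M from 0.180 M.

the same everywhere: Xc 0.0120 M
- dawn: Xa 0.120 M
- spring: Xa 0.0480 M
- autumn: Xa 0.180 M
- dusk: Xa 0.0400 M; time 4.4 h

| dawn run: time / h | dawn run: [Xp] / M | spring run: time / h | spring run: [Xp] / M | autumn run: time / h | autumn run: [Xp] / M |
|---|---|---|---|---|---|
| 0.16 | 0.0048 | 0.16 | 0.0017 | 0.16 | 0.0059 |
| 0.48 | 0.0124 | 0.48 | 0.0052 | 0.48 | 0.0182 |
| 0.92 | 0.0207 | 0.92 | 0.0079 | 0.92 | 0.0309 |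
| 1.5 | 0.0301 | 1.5 | 0.0124 | 1.5 | 0.0449 |
| 2.1 | 0.0363 | 2.1 | 0.0153 | 2.1 | 0.0554 |
| 2.8 | 0.0432 | 2.8 | 0.0163 | 2.8 | 0.0640 |
| 3.6 | 0.0474 | 3.6 | 0.0180 | 3.6 | 0.0699 |
| 4.4 | 0.0504 | 4.4 | 0.0201 | 4.4 | 0.0740 |

(readings scatter by 4 × 10⁻⁴ M)

- Overall: Xa -> Xp, with Xc as catalyst.
- Constant volume, constant temperature.
- An order is taken over about fifteen percent of the charge, up and down.

- the exponent of [Xa] in the starting rate at the charge of the dawn run (at the point where two percent of the Xa have become Xp) (one fixed amount of Xp, the same in the runs compared)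
- Xp in the dusk run at 4.4 h, as a share of the Xa charged

Dividing the autumn amount by the spring amount lets time drop out. The logarithm of that ratio over the logarithm of the charge ratio reads 0.986 from these two scattered readings, and I call this number the charge exponent. A value near one is what pseudo-first-order behaviour in Xa looks like, and I commit to the same value for the starting rate at a fixed amount of Xp. Scaling the spring run down to the dusk charge with this exponent, I reckon 0.0168 M of Xp in the dusk run at 4.4 h, a share of 42.0% of its charge.

The forecast gives 1 for the exponent and 42% for the dusk run, on the ground that “the curves overlay when scaled by charge”.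

The flask gives 1.0 for the exponent and 41.3% for the dusk run.

    2 Xc ⇌ Xc2, settled at all times (837.0 M⁻¹)
    Xc + Xa → Xp + Xc (95.40 M⁻¹ h⁻¹)
    Xp → L (0.05256 h⁻¹)
    Xa → Z (0.1656 h⁻¹)

In these steps Xa and Xp each stand to the first power, and the Xc charged is 0.0120 M in the dusk run, as in the dawn run. I put the charge exponent to use once more, on the rates at the fixed amount of Xp. From the dawn run's 0.026 M h⁻¹, the charge ratio raised to 0.986 gives 0.0393 M h⁻¹ for the autumn run, which stands at 0.040 M h⁻¹.

(Readings and results come from a simulation on assumed constants.)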